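The carbocyclic six-membered ring C1–C8–C7–C6–C5–C9 of the bicyclo[3.3.1]nonane core is disconnected at C7–C8 and C5–C9. The plan exploits that C8 lies β to the C9 carbonyl and that C5 and C7 flank C6: with a temporary carbonyl at C6 they become the α- and γ-carbons of a geranylated acetoacetate dianion, while C8 and C9 are the β-carbon and an ester of an isopropylidenemalonate. One Michael–Claisen annulation of these acyclic partners forms both bonds and gives a 4-geranyl-5,5-dimethylcyclohexane-1,3-dione. The C6 oxygen is then erased by reductive carbonyl transposition; malonyl dichloride bridging, bridgehead geranylation under a chiral lithium amide and C3 aroylation complete the target.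

Key step: step 2

Numbering remark: atom numbers are those of the bicyclic core of the target and are kept for all intermediates (C1 prenyl-bearing bridgehead, C2–C3–C4 β-diketone bridge, C5 geranyl-bearing bridgehead, C6 CH2, C7 geranyl-bearing CH, C8 CMe2, C9 bridging ketone); geranyl = (2E)-3,7-dimethylocta-2,6-dien-1-yl, prenyl = 3-methylbut-2-en-1-yl.

Remark on stereochemistry: compounds 5–17 are racemic; their SMILES show the enantiomer that leads to 24, and C7 is left undefined in 5–7, where it is configurationally labile.

Remark on the chiral base: the bis-lithium amide of step 9 has to deprotonate the (1R,5S,7R) enantiomer of 17 faster; which enantiomer of the amide does so is to be established in a test run.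

Step 1
Reactants: 1 methyl acetoacetate; 2 geranyl bromide
Product: 3 methyl (6E)-7,11-dimethyl-3-oxododeca-6,10-dienoate
Conditions: NaH, THF, 0 °C; n-BuLi, 0 °C; then 2, 0 °C to rt; dilute HCl
Reagents that add atoms: none
Why: The sodium–lithium dianion of the β-keto ester reacts with the allylic bromide only at its more basic γ-carbon (γ-alkylation of a β-keto ester dianion), and no stereocenter is formed.

Step 2
Reactants: 3 methyl (6E)-7,11-dimethyl-3-oxododeca-6,10-dienoate; 4 dimethyl isopropylidenemalonate
Product: 7 4-geranyl-5,5-dimethylcyclohexane-1,3-dione (racemic), via Michael adduct triester 5 (not isolated), via cyclic diester 6 (not isolated)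
Conditions: NaH, THF, 0 °C; n-BuLi, 0 °C; 4, −78 to 0 °C; then MeOH, 60 °C; then 2 M NaOH, 60 °C; then HCl to pH 3, 50 °C
Reagents that add atoms: none
Why: The sodium–lithium dianion of 3 adds through its γ-carbon (C7) to the β-carbon (C8) of the doubly activated alkene 4 to give dianion 5, and once methanol has protonated the malonate the remaining β-keto ester enolate carbon (C5) attacks one malonate ester carbonyl (C9) and expels methoxide to give 6, whose two ester groups are then lost by saponification and decarboxylation of the β-keto acids. The closest known reaction type is the Michael–Claisen synthesis of 5,5-dimethylcyclohexane-1,3-diones, here run with a 1,3-dicarbonyl dianion as the γ-selective Michael donor towards an alkylidenemalonate. The single ring that closes does so by a 6-(enolexo)-exo-trig Claisen (Dieckmann-type) acylation. C7 is the only stereocenter formed; nothing controls it and it stays epimerizable beside the C6 carbonyl, so 7 is racemic and the absolute configuration is chosen later (step 9). The step needs regiochemistry (conjugate addition at C7 and acylation at C5, not the reverse) and 1,4- rather than 1,2-attack: the first is secured because only the γ-carbanion of the dianion is reactive enough for the hindered β,β-dimethyl acceptor while the α-carbon stays a stabilized enolate, and the second because the malonate esters are cross-conjugated and shielded. The alternative closure of the malonate carbon onto the acetoacetate ester would create a quaternary carbon beside C8 and is disfavoured.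

Step 3
Reactants: 7 4-geranyl-5,5-dimethylcyclohexane-1,3-dione
Product: 8 rac-6-geranyl-3-methoxy-5,5-dimethylcyclohex-2-en-1-one
Conditions: HC(OMe)3, MeOH, TsOH (cat.), rt
Reagents that add atoms: trimethyl orthoformate COC(OC)OC, methanol CO
Why: Acid-catalysed O-methylation of the cyclic 1,3-dione (vinylogous ester formation) should place the methoxy group on the less hindered carbonyl carbon C9, remote from the geranyl-bearing C7, so that C6 remains the enone carbonyl, and the minor regioisomer is removed by chromatography.

Step 4
Reactants: 8 rac-6-geranyl-3-methoxy-5,5-dimethylcyclohex-2-en-1-one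
Product: 10 rac-4-geranyl-5,5-dimethylcyclohex-2-en-1-one, via hydroxy enol ether 9 (not isolated)
Conditions: LiAlH4, Et2O, 0 °C; then 1 M HCl, THF, rt
Reagents that add atoms: none
Why: 1,2-Reduction of the vinylogous ester carbonyl followed by acid hydrolysis of the hydroxy enol ether and loss of water (Stork–Danheiser 1,3-carbonyl transposition) erases the C6 oxygen and leaves the enone carbonyl at C9, with C7 now configurationally fixed but still racemic.

Step 5
Reactants: 10 rac-4-geranyl-5,5-dimethylcyclohex-2-en-1-one; 11 prenyl bromide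
Product: 12 rac-4-geranyl-5,5-dimethyl-6-prenylcyclohex-2-en-1-one (C1 epimers)
Conditions: LiN(i-Pr)2, THF, −78 °C; then 11, DMPU, −78 to −20 °C
Reagents that add atoms: none
Why: Kinetic deprotonation of the enone occurs at its only α′ position (C1) and the cross-conjugated enolate is alkylated by the allylic bromide (α′-alkylation of an enone), giving C1 epimers that do not matter because C1 is planarized again in step 7.

Step 6
Reactants: 12 rac-4-geranyl-5,5-dimethyl-6-prenylcyclohex-2-en-1-one
Product: 13 trimethylsilyl enol ether of 4-geranyl-3,3-dimethyl-2-prenylcyclohexanone (double bond C9=C5)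
Conditions: Li[HB(s-Bu)3], THF, −78 °C; then Me3SiCl, Et3N, −78 to 0 °C
Reagents that add atoms: chlorotrimethylsilane C[Si](C)(C)Cl
Why: The bulky borohydride delivers hydride to the unsubstituted β-carbon C6 (1,4-reduction of a cyclohexenone) and the regiodefined C9–C5 enolate is trapped on oxygen before it can equilibrate.

Step 7
Reactants: 13 trimethylsilyl enol ether; 14 malonyl dichloride
Product: 16 rac-(1R,5S,7R)-7-geranyl-4-hydroxy-8,8-dimethyl-1-prenylbicyclo[3.3.1]non-3-ene-2,9-dione, via C5-malonyl acid chloride 15 (not isolated)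
Conditions: 14, Et2O, −20 °C to rt; then KOH (aq), BnEt3NCl, rt; then dilute HCl
Reagents that add atoms: none
Why: Malonyl dichloride acylates the silyl enol ether carbon C5 and then, after enolization towards C1, the hindered C1 (Effenberger α,α′-annulation of a cyclohexanone enol ether), and because the three-carbon bridge can only span two axial positions it should close on the ring face opposite to the equatorial C7 geranyl group, which sets C1 and C5 relative to C7 (geranyl exo).

Step 8
Reactants: 16 bicyclic enolized trione
Product: 17 rac-(1R,5S,7R)-7-geranyl-4-methoxy-8,8-dimethyl-1-prenylbicyclo[3.3.1]non-3-ene-2,9-dione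
Conditions: HC(OMe)3, MeOH, TsOH (cat.), 50 °C
Reagents that add atoms: trimethyl orthoformate COC(OC)OC, methanol CO
Why: Acid-catalysed O-methylation of the enolized β-diketone (vinylogous ester formation) masks the acidic enol and should occur mainly at the C4 oxygen, remote from the quaternary C1, the minor C2-methoxy isomer being separated.

Step 9
Reactants: 17 racemic methyl vinylogous ester; 2 geranyl bromide
Product: 18 (1R,5S,7R)-5,7-digeranyl-4-methoxy-8,8-dimethyl-1-prenylbicyclo[3.3.1]non-3-ene-2,9-dione
Conditions: dilithium 1,2-diphenyl-N,N′-bis(1-phenylethyl)ethane-1,2-diamide (0.55 equiv; all four stereocenters of like configuration, enantiomer matched to (1R,5S,7R)-17; made in the flask from the diamine and n-BuLi), LiCl, THF, −100 °C; then 2, −78 °C; stopped at partial conversion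
Reagents that add atoms: none
Why: Bridgehead deprotonation at C5, acidified by the C9 ketone and the neighbouring enol-ether carbon, followed by alkylation with retention (bridgehead lithiation–alkylation) installs the second geranyl group, and the C2-symmetric chiral bis-lithium amide is expected to deprotonate one enantiomer of racemic 17 faster (kinetic resolution), so that 18 should be obtained as the (1R,5S,7R) enantiomer while the unreacted antipode is separated.

Step 10
Reactants: 19 3,4-dihydroxybenzoic acid
Product: 21 3,4-bis(tert-butyldimethylsilyloxy)benzoic acid, via tris-silyl derivative 20 (not isolated)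
Conditions: t-BuMe2SiCl (3.3 equiv), imidazole, DMF, rt; then AcOH, THF, H2O, rt
Reagents that add atoms: tert-butyldimethylsilyl chloride CC(C)(C)[Si](C)(C)Cl
Why: Exhaustive silylation followed by selective hydrolysis of the labile silyl ester (silyl protection of phenols) masks both phenols against the organolithium of step 12.

Step 11
Reactants: 21 3,4-bis(tert-butyldimethylsilyloxy)benzoic acid
Product: 22 3,4-bis(tert-butyldimethylsilyloxy)benzoyl chloride
Conditions: (COCl)2, DMF (cat.), CH2Cl2, 0 °C to rt
Reagents that add atoms: oxalyl chloride O=C(Cl)C(Cl)=O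
Why: Oxalyl chloride with catalytic DMF converts the acid into the acid chloride by chloroiminium (Vilsmeier-type) activation without cleaving the aryl silyl ethers.

Step 12
Reactants: 18 C5-geranylated vinylogous ester; 22 3,4-bis(tert-butyldimethylsilyloxy)benzoyl chloride
Product: 23 (1S,5S,7R)-3-[3,4-bis(tert-butyldimethylsilyloxy)benzoyl]-5,7-digeranyl-4-methoxy-8,8-dimethyl-1-prenylbicyclo[3.3.1]non-3-ene-2,9-dione
Conditions: lithium 2,2,6,6-tetramethylpiperidide, THF, −78 °C; then 22, −78 °C
Reagents that add atoms: none
Why: The hindered amide removes the vinylic C3 proton of the β-methoxy enone and the resulting vinyllithium is C-acylated by the acid chloride (α-lithiation–acylation of a vinylogous ester), both bridgeheads being quaternary by now.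

Step 13
Reactants: 23 protected triketone
Product: 24 (1S,5S,7R)-3-(3,4-dihydroxybenzoyl)-5,7-digeranyl-4-hydroxy-8,8-dimethyl-1-prenylbicyclo[3.3.1]non-3-ene-2,9-dione (target)
Conditions: LiOH, dioxane, H2O (degassed), 90 °C; then dilute HCl
Reagents that add atoms: lithium hydroxide [Li+].[OH-]
Why: Hydroxide adds to C4 and expels methoxide (addition–elimination hydrolysis of the vinylogous ester) and also cleaves both aryl silyl ethers, so that one operation should release the enolized β-triketone and the catechol without touching any stereocenter.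

Compound list
1 | methyl acetoacetate | COC(=O)CC(C)=O | starting material
2 | geranyl bromide, (2E)-1-bromo-3,7-dimethylocta-2,6-diene | CC(C)=CCC/C(C)=C/CBr | starting material
3 | methyl (6E)-7,11-dimethyl-3-oxododeca-6,10-dienoate | COC(=O)CC(=O)CC/C=C(\C)CCC=C(C)C | intermediate
4 | dimethyl isopropylidenemalonate, dimethyl 2-(propan-2-ylidene)propanedioate | COC(=O)C(=C(C)C)C(=O)OC | starting material
5 | dimethyl 2-{3-geranyl-6-methoxy-2-methyl-4,6-dioxohexan-2-yl}propanedioate (Michael adduct) | COC(=O)CC(=O)C(C/C=C(\C)CCC=C(C)C)C(C)(C)C(C(=O)OC)C(=O)OC | intermediate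
6 | dimethyl 5-geranyl-6,6-dimethyl-2,4-dioxocyclohexane-1,3-dicarboxylate | COC(=O)C1C(=O)C(C(=O)OC)C(=O)C(C/C=C(\C)CCC=C(C)C)C1(C)C | intermediate
7 | 4-[(2E)-3,7-dimethylocta-2,6-dien-1-yl]-5,5-dimethylcyclohexane-1,3-dione (racemic) | CC(C)=CCC/C(C)=C/CC1C(=O)CC(=O)CC1(C)C | intermediate
8 | rac-6-[(2E)-3,7-dimethylocta-2,6-dien-1-yl]-3-methoxy-5,5-dimethylcyclohex-2-en-1-one | CC(C)=CCC/C(C)=C/C[C@@H]1C(=O)C=C(OC)CC1(C)C | intermediate
9 | 6-geranyl-3-methoxy-5,5-dimethylcyclohex-2-en-1-ol (carbinol epimers) | CC(C)=CCC/C(C)=C/C[C@@H]1C(O)C=C(OC)CC1(C)C | intermediate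
10 | rac-4-[(2E)-3,7-dimethylocta-2,6-dien-1-yl]-5,5-dimethylcyclohex-2-en-1-one | CC(C)=CCC/C(C)=C/C[C@@H]1C=CC(=O)CC1(C)C | intermediate
11 | prenyl bromide, 1-bromo-3-methylbut-2-ene | CC(C)=CCBr | starting material
12 | rac-4-geranyl-5,5-dimethyl-6-(3-methylbut-2-en-1-yl)cyclohex-2-en-1-one (epimers at the prenyl-bearing carbon) | CC(C)=CCC/C(C)=C/C[C@@H]1C=CC(=O)C(CC=C(C)C)C1(C)C | intermediate
13 | {[4-geranyl-5,5-dimethyl-6-(3-methylbut-2-en-1-yl)cyclohex-1-en-1-yl]oxy}trimethylsilane | CC(C)=CCC/C(C)=C/C[C@@H]1CC=C(O[Si](C)(C)C)C(CC=C(C)C)C1(C)C | intermediate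
14 | malonyl dichloride | O=C(Cl)CC(Cl)=O | starting material
15 | 3-[5-geranyl-4,4-dimethyl-3-(3-methylbut-2-en-1-yl)-2-oxocyclohexyl]-3-oxopropanoyl chloride | CC(C)=CCC/C(C)=C/C[C@@H]1CC(C(=O)CC(Cl)=O)C(=O)C(CC=C(C)C)C1(C)C | intermediate
16 | rac-(1R,5S,7R)-7-geranyl-4-hydroxy-8,8-dimethyl-1-(3-methylbut-2-en-1-yl)bicyclo[3.3.1]non-3-ene-2,9-dione | CC(C)=CCC/C(C)=C/C[C@@H]1C[C@@H]2C(=O)[C@@](CC=C(C)C)(C(=O)C=C2O)C1(C)C | intermediate
17 | rac-(1R,5S,7R)-7-geranyl-4-methoxy-8,8-dimethyl-1-(3-methylbut-2-en-1-yl)bicyclo[3.3.1]non-3-ene-2,9-dione | CC(C)=CCC/C(C)=C/C[C@@H]1C[C@@H]2C(=O)[C@@](CC=C(C)C)(C(=O)C=C2OC)C1(C)C | intermediate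
18 | (1R,5S,7R)-5,7-bis[(2E)-3,7-dimethylocta-2,6-dien-1-yl]-4-methoxy-8,8-dimethyl-1-(3-methylbut-2-en-1-yl)bicyclo[3.3.1]non-3-ene-2,9-dione | CC(C)=CCC/C(C)=C/C[C@@H]1C[C@]2(C/C=C(\C)CCC=C(C)C)C(=O)[C@@](CC=C(C)C)(C(=O)C=C2OC)C1(C)C | intermediate
19 | 3,4-dihydroxybenzoic acid | OC(=O)c1ccc(O)c(O)c1 | starting material
20 | tert-butyldimethylsilyl 3,4-bis(tert-butyldimethylsilyloxy)benzoate | CC(C)(C)[Si](C)(C)OC(=O)c1ccc(O[Si](C)(C)C(C)(C)C)c(O[Si](C)(C)C(C)(C)C)c1 | intermediate
21 | 3,4-bis(tert-butyldimethylsilyloxy)benzoic acid | OC(=O)c1ccc(O[Si](C)(C)C(C)(C)C)c(O[Si](C)(C)C(C)(C)C)c1 | intermediate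
22 | 3,4-bis(tert-butyldimethylsilyloxy)benzoyl chloride | ClC(=O)c1ccc(O[Si](C)(C)C(C)(C)C)c(O[Si](C)(C)C(C)(C)C)c1 | intermediate
23 | (1S,5S,7R)-3-[3,4-bis(tert-butyldimethylsilyloxy)benzoyl]-5,7-bis[(2E)-3,7-dimethylocta-2,6-dien-1-yl]-4-methoxy-8,8-dimethyl-1-(3-methylbut-2-en-1-yl)bicyclo[3.3.1]non-3-ene-2,9-dione | CC(C)=CCC/C(C)=C/C[C@@H]1C[C@]2(C/C=C(\C)CCC=C(C)C)C(=O)[C@@](CC=C(C)C)(C(=O)C(C(=O)c3ccc(O[Si](C)(C)C(C)(C)C)c(O[Si](C)(C)C(C)(C)C)c3)=C2OC)C1(C)C | intermediate
24 | (1S,5S,7R)-3-(3,4-dihydroxybenzoyl)-5,7-bis[(2E)-3,7-dimethylocta-2,6-dien-1-yl]-4-hydroxy-8,8-dimethyl-1-(3-methylbut-2-en-1-yl)bicyclo[3.3.1]non-3-ene-2,9-dione | CC(C)=CCC/C(C)=C/C[C@@H]1C[C@]2(C/C=C(\C)CCC=C(C)C)C(=O)[C@@](CC=C(C)C)(C(=O)C(C(=O)c3ccc(O)c(O)c3)=C2O)C1(C)C | target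

Total step count: 13. Longest linear sequence: 11 steps (steps 1–9, 12 and 13); steps 10 and 11 prepare the acid chloride 22.

Steps most likely to fail

Step 2 (key step). What may go wrong is proton transfer from the allylic methyl groups of 4 to the strongly basic dianion, or attack on an ester carbonyl, in place of conjugate addition, so that no C7–C8 bond forms. The fallback sets out from 3 and moves the Michael step to a Lewis-acid manifold. Compound 3 is converted (Et3N, Me3SiCl; then LiN(i-Pr)2, Me3SiCl) into the 1,3-bis(trimethylsilyloxy)diene F1. F1 is added to 4 with TiCl4 in CH2Cl2 at −78 °C (vinylogous Mukaiyama–Michael addition through its terminal carbon C7). Aqueous work-up should give the triester 5, which is isolated, cyclized with NaOMe in MeOH to 6, then saponified and decarboxylated as in the main route. The route is rejoined at 7.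

Step 9. What may go wrong is poor discrimination between the two enantiomers of 17 by the chiral base, or slow bridgehead deprotonation, leaving 18 of insufficient enantiomeric purity. The fallback sets out from racemic 17, which is resolved by preparative chromatography on a chiral stationary phase. The (1R,5S,7R) enantiomer is then deprotonated with achiral LiN(i-Pr)2 in THF at −78 °C and alkylated with 2 (bridgehead lithiation–alkylation). The route is rejoined at 18; this fallback makes no new compound (F0).

Step 3. What may go wrong is methylation on the other oxygen, which would leave the enone carbonyl at C9 and make the reductive transposition of step 4 remove the wrong oxygen. The fallback sets out from 7 and uses that isomer productively, the regioisomeric vinylogous ester F2 (methoxy on C6). F2 is deprotonated at its α′ carbon C1 with LiN(i-Pr)2 and alkylated with 11 (alkylation of a vinylogous ester enolate) to give the prenylated vinylogous ester F3. Li in liquid NH3 and THF at −78 °C then expels methoxide and reduces the enone so formed (dissolving-metal reduction of a β-alkoxy enone). After removal of NH3 the regiodefined lithium enolate is silylated with Me3SiCl and Et3N. The route is rejoined at 13, bypassing 8, 10 and 12.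

Further compounds
F1 | step 2 | (6E)-1-methoxy-7,11-dimethyl-1,3-bis(trimethylsilyloxy)dodeca-1,3,6,10-tetraene (enol ether geometry not defined) | COC(O[Si](C)(C)C)=CC(O[Si](C)(C)C)=CC/C=C(\C)CCC=C(C)C
F0 | step 9 | none | none
F2 | step 3 | rac-4-[(2E)-3,7-dimethylocta-2,6-dien-1-yl]-3-methoxy-5,5-dimethylcyclohex-2-en-1-one | CC(C)=CCC/C(C)=C/C[C@@H]1C(OC)=CC(=O)CC1(C)C
F3 | step 3 | rac-4-[(2E)-3,7-dimethylocta-2,6-dien-1-yl]-3-methoxy-5,5-dimethyl-6-(3-methylbut-2-en-1-yl)cyclohex-2-en-1-one (epimers at the prenyl-bearing carbon) | CC(C)=CCC/C(C)=C/C[C@@H]1C(OC)=CC(=O)C(CC=C(C)C)C1(C)C
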